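**Retrosynthetic overview**
1. The only strategic bond is the acyl C–O bond of the ester. Cutting it gives hexacosanoic acid (C26) and 2-phenylethanol.
2. Both fragments are catalogue chemicals, so no C–C bond has to be made.
3. No ring is formed. The single benzene ring is bought as part of the alcohol.
4. The target has no stereocentre, so the route is one condensation.

Assumption: the target has no stereocentre or stereogenic double bond, so the achiral compound itself meets the "single enantiomer" requirement.

**Step 1**
Reactants: 1 hexacosanoic acid (cerotic acid), 2 phenethyl alcohol (2-phenylethanol, 3 equiv)
Product: 3 phenethyl hexacosanoate (2-phenylethyl n-hexacosanoate, target)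
Conditions: p-toluenesulfonic acid monohydrate (p-CH3C6H4SO3H·H2O, 5 mol %), toluene, reflux (about 111 °C), Dean–Stark arm packed with activated 4 Å molecular sieves, 8–12 h; warm wash with aq NaHCO3; recrystallise from acetone or triturate with cold MeOH to remove excess 2
Reagents that add atoms: none
Why: This is a Fischer esterification in which hot toluene dissolves the waxy C26 acid, excess cheap primary alcohol and continuous water removal drive the equilibrium to the ester, the saturated chain and phenyl ring are inert to catalytic sulfonic acid, and no stereocentre is formed.

Atom balance: C26H52O2 + C8H10O gives C34H60O2 + H2O.

**Compound list**
1 | hexacosanoic acid (cerotic acid) | CCCCCCCCCCCCCCCCCCCCCCCCCC(=O)O | starting material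
2 | phenethyl alcohol (2-phenylethanol) | OCCc1ccccc1 | starting material
3 | phenethyl hexacosanoate (2-phenylethyl n-hexacosanoate) | CCCCCCCCCCCCCCCCCCCCCCCCCC(=O)OCCc1ccccc1 | target

**Total step count:** 1
**Longest linear sequence:** 1

**Steps most likely to fail**
The route has only one step, so the ranking has one entry.

Step 1 is the risk. Compound 1 is usually handled on a small scale, so very little water forms and it is hard to remove. The equilibrium may then stall. Leftover waxy acid is difficult to separate from the waxy ester, and it forms soap emulsions in the bicarbonate wash.

The fallback replaces the reversible acid-catalysed condensation with an irreversible acylation under basic conditions, using a preformed and isolated acyl donor. It sets out from compound 1. Compound 1 is warmed with SOCl2 (1.5 equiv) and a catalytic drop of DMF in toluene at 70 °C until gas evolution stops. The volatiles are then stripped to leave hexacosanoyl chloride F1. This is redissolved in CH2Cl2/toluene and treated with 2 (1.1 equiv), pyridine (1.5 equiv) and catalytic 4-dimethylaminopyridine at 0 °C to room temperature. The fallback comes back to the route at compound 3. Any surviving acyl chloride is hydrolysed on work-up, and the ester is recrystallised as before.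

**Further compounds**
F1 | step 1 | hexacosanoyl chloride | CCCCCCCCCCCCCCCCCCCCCCCCCC(=O)Cl
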